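## Analysis of the target

Target **22** is a 2,3-epoxycyclohexanone. The ring is numbered C1 (ketone), C2 (methyl-bearing epoxide carbon), C3 (epoxide CH), C4 (CH2), C5 and C6. C5 carries a 1,1-disubstituted alkene carbon C7, which is bonded to the carbinol carbon C8 and on to a prenyl group. The C6 and C8 oxygens are both esterified with 3-methylbut-2-enoic acid. There are five stereocentres: C2, C3, C5 and C6 on the ring (all S) and C8 (R). The C5 side chain and the C6 acyloxy group are trans. The epoxide oxygen lies on the face of the C5 side chain, hence trans to the C6 ester. C8 is separated from the ring by the sp2 carbon C7 and cannot be set by relay from the ring. Sensitive groups are the epoxy ketone, the α-acyloxy ketone (C6–H can epimerise, the ester can migrate), the two senecioates (deconjugation), the allylic C8 ester and the electron-rich prenyl alkene. The main difficulties are three things. The epoxide sits on the face that nucleophilic epoxidation of a 5-substituted 2-methylcyclohexenone normally avoids. Five alkenes of different kinds are present at the end. C8 needs reagent control. The strategy rests on one structural fit: the C6–O bond, the C5–C7 bond trans to it, the unsubstituted C4 and the methyl group on C2 match, atom for atom, the endo [4+2] adduct of 3-methylfuran (**1**) with an acrylate. The furan oxygen becomes the C6 oxygen, and the second bridge bond (C3–O) is strain that can be spent to make the C2=C3 enone.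

## Retrosynthetic reasoning

Ring atoms keep the target numbering in all intermediates. In the von Baeyer names of the bicycles, C1, C2, C3, C4, C5, C6 correspond to ring C6, C5, C4, C3, C2, C1.

**Epoxy ketone.** The C1 carbonyl of **22** is traced to the carbinol **21**, the two epoxide C–O bonds to the allylic alcohol **20**, and **20** to the enone **19** by 1,2-reduction. Direct nucleophilic epoxidation of **19** would be expected to go anti to the C5 substituent, which is the wrong face. Axial hydride delivery to C1 instead gives a hydroxyl cis to the side chain and trans to the C6 ester, and a hydroxyl-directed epoxidation then places the oxygen syn to it. The directed oxidant only touches the alkene next to the free hydroxyl, so the prenyl alkene is spared.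

**Ester C–O bonds.** Both senecioate bonds of **19** are cut to the diol **17** and two molecules of **18**. The esters come late because they would not survive the organometallic and enolate steps, and both hydroxyls can be acylated in one operation.

**C7–C8.** This is the only carbon–carbon bond outside the ring that is not already in a commercial fragment. Cutting it gives the alkenyl triflate **14** and the aldehyde **16** (from **15**). The forward nickel/chromium coupling tolerates the enone and the free hydroxyl, and a chiral ligand on chromium can set C8.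

**C3–O (retro-elimination).** The 6-hydroxy enone **14** is the β-elimination product of the oxa-bridged ketone **12** (through the silyl ether **13**). C6 is a bridgehead, so the ketone can enolise only towards C2 and the opening has one possible direction. A carbonyl group on C5 would offer a second enolate that could expel the bridge from C6. For that reason the acyl group of the cycloadduct is turned into the alkenyl triflate before the C1 ketone is unveiled.

**Functional-group changes on the bicycle.** **12** comes from **11** and **10** (oxidation, desilylation). The triflate **10** comes from the methyl ketone **8** through its kinetic enolate **9**. The bond from C7 to the future methylene carbon is made by adding a methyl nucleophile to the Weinreb amide **7**. The C1 oxygen of **6** comes from hydroboration of the only alkene in **4** (through **5**), so this step has to precede the introduction of every other alkene. The silyl group in **7** masks the C1 hydroxyl during the enolate chemistry. **4** comes from **3** by acyl transfer.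

**C3–C4 and C5–C6.** Cutting these two bonds in **3** gives **1** and **2**, both commercial. The forward cycloaddition must be regioselective (methyl distal to acyl), endo (acyl anti to the oxygen bridge, which gives trans C5/C6) and face-selective.

## Alternatives that were turned down

**Alternative 1:** The ring is opened at C1–C2. This leads to the open-chain aldehyde A2, in which C2 is part of a (Z)-iodoalkene and C1 is a formyl group. Forward, an intramolecular NiCl2/CrCl2 alkenyl–aldehyde coupling would close the ring and give the cyclohexenol A1, which is the same compound as **20**.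
- For: ring, C2=C3 alkene and the directing C1 carbinol arrive in one step, two operations before the target. There is no regiochemical question like that of **1**.
- Against: A2 must already contain C5, C6 and C8, so three stereocentres have to be built by acyclic control before the ring exists. A2 is an α-acyloxy aldehyde; C6 can epimerise and the acyloxy group is liable to reductive loss under divalent chromium. The C1 configuration would depend on the conformation of a flexible chain in the closing transition state. The trisubstituted (Z)-iodoalkene needs its own stereoselective synthesis.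
- Comparison: on regiochemistry this alternative is stronger. The chosen route offers instead that C5 and C6 are fixed together by the geometry of one catalytic cycloaddition of two commercial compounds, and that C1 is set on a rigid ring (step 13). A linear build of A2 is unlikely to match the step count.

**Alternative 2:** Both ring C–O bonds at C3 and C6 are traced to one molecule of oxygen, giving the cyclohexa-1,3-diene A4. Forward, sensitised photooxygenation would add across C3 and C6 from the face opposite the C5 substituent to give the endoperoxide A3. Base-induced isomerisation to the 6-hydroxy-3-ketone, epoxidation and a Wharton transposition would then move the C3 oxygen to C1.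
- For: the C6 oxygen goes in trans to C5 by steric approach control, and the oxidant is cheap. A4 has the substitution pattern of a phellandrene-type terpene, so C5 might come from the chiral pool instead of a chiral catalyst. On that point it is stronger than the chosen route.
- Against: the prenyl alkene of A4, and less so its 1,1-disubstituted alkene, are good partners for the ene reaction with singlet oxygen, so chemoselectivity in the key step is doubtful. A4 can drift to conjugated or aromatic isomers. The isomerisation of A3 must choose C3–H over C6–H. The oxygen relay costs about four extra steps, uses hydrazine (so the esters must come late), and ends in a 1,6-diol whose hydroxyls must be told apart.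
- Comparison: the chosen route places the C1 oxygen by hydroboration of a single alkene before any other alkene is present, and pays with a chiral catalyst for what the chiral pool would give here.

**Alternative 3:** C4–C5 and C1–C6 are cut, giving the 1-silyloxy diene A6 and the enynone A7. Forward, an endo Diels–Alder reaction under chiral oxazaborolidinium catalysis would give the cyclohexene A5. Its acetyl group on C6 stands for the later C6 oxygen (Baeyer–Villiger oxidation) and its silylalkyne on C5 for the side chain.
- For: the carbocycle forms with the methyl group, the C2=C3 alkene and an oxygen on C1 already in place. The regiochemistry is dictated by a strongly polarised 1-oxygenated diene, which is more secure than the methyl group of **1**.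
- Against: the endo mode puts the C1 silyloxy group cis to the C6 acetyl group in A5, whereas the directing carbinol must be trans to the C6 oxygen. C1 would have to be erased by oxidation and reset by the same reduction as in step 13. The Baeyer–Villiger oxidation competes with peracid epoxidation of the electron-rich C2=C3 alkene. The β-silyloxy ketone A5 can eliminate to a dienone. A6 and A7 each need several steps, and the alkyne must still be turned into the branched allylic alcohol, so nothing is saved in the side chain.
- Comparison: the chosen route has the less certain regiochemistry. It delivers the C6 oxygen itself, trans to C5 by the geometry of the bicycle, and creates the enone without any oxidation-state correction.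

Key step: step 1

Assumption: the facial sense of the copper–bis(oxazoline) catalyst with **1** is taken to follow that known for furan and cyclopentadiene (hence the (R,R)-ligand), and the sense of the sulfonamide ligand in step 11 is assigned by analogy; the antipode of either ligand is available if an assignment proves reversed.

## Route

Step 1
Reactants: 1 3-methylfuran; 2 3-acryloyl-1,3-oxazolidin-2-one
Product: 3 endo adduct 3-[(1R,2R,4R)-5-methyl-7-oxabicyclo[2.2.1]hept-5-ene-2-carbonyl]-1,3-oxazolidin-2-one
Conditions: Cu(SbF6)2 (10 mol %), 2,2'-(propane-2,2-diyl)bis[(4R)-4-tert-butyl-4,5-dihydro-1,3-oxazole] (11 mol %), 1 (5 equiv), CH2Cl2, −78 °C; cold filtration through silica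
Reagents that add atoms: none
Why: The imide 2 binds the cationic divalent copper centre through both carbonyl oxygens in a square-planar complex with the s-cis enoyl conformation, which lowers its LUMO and lets one tert-butyl group of the ligand shield one alkene face. The furan then adds in a concerted, asynchronous [4+2] cycloaddition; the closest known reaction is the same catalyst system with unsubstituted furan and this acrylimide. The six-membered carbocycle C1–C6 is closed intermolecularly by suprafacial addition across the furan 2,5-positions, forming C3–C4 and C5–C6 and leaving the furan oxygen as the one-atom bridge. The methyl group raises the HOMO coefficient at the adjacent furan α-carbon, which bonds first to the acrylate β-carbon (C4), so methyl and acyl should end up distal, on C2 and C5. C5 is set by the ligand-controlled face of the dienophile. The bridgeheads C6 and C3 follow from the endo transition state, which places the acyl group anti to the oxygen bridge, that is C5–C7 trans to C6–O. The step needs regio-, endo- and facial selectivity under kinetic control; −78 °C, excess 1 and a cold work-up are meant to suppress cycloreversion, which would feed the exo isomer and erode enantiopurity.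

Step 2
Reactants: 3 endo imide adduct
Product: 4 (1R,2R,4R)-N-methoxy-N,5-dimethyl-7-oxabicyclo[2.2.1]hept-5-ene-2-carboxamide (endo)
Conditions: MeNH(OMe)·HCl, AlMe3, CH2Cl2, −20 to 0 °C; aq. potassium sodium tartrate
Reagents that add atoms: N,O-dimethylhydroxylamine hydrochloride, CNOC.Cl
Why: Aluminium amide transamidation of N-acyl oxazolidinones attacks the exocyclic carbonyl selectively; the reagent is weakly basic, so C5 should not be deprotonated and the endo configuration and the bridge stay intact, and the low temperature lets acyl transfer outrun cycloreversion.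

Step 3
Reactants: 4 endo Weinreb amide
Product: 6 (1S,2R,4R,5R,6R)-6-hydroxy-N-methoxy-N,5-dimethyl-7-oxabicyclo[2.2.1]heptane-2-carboxamide (amide endo; methyl endo; hydroxyl exo), via alkylborane 5 (not isolated)
Conditions: BH3·THF (1.5 equiv), THF, 0 °C; then 30 % H2O2, 3 M NaOH, 0 °C
Reagents that add atoms: hydrogen peroxide, OO
Why: Hydroboration–oxidation: boron adds to the less substituted alkene carbon (C1) from the exo face of the strained alkene, much faster than borane reduces a tertiary amide at 0 °C, and the C–B bond is oxidised with retention; the new centres at C1 (exo oxygen) and C2 (endo methyl) are both removed later.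

Step 4
Reactants: 6 exo alcohol
Product: 7 (1S,2R,4R,5S,6R)-N-methoxy-N,5-dimethyl-6-(triethylsilyloxy)-7-oxabicyclo[2.2.1]heptane-2-carboxamide
Conditions: Et3SiCl, imidazole, DMF, 0 °C to rt
Reagents that add atoms: chlorotriethylsilane, CC[Si](Cl)(CC)CC
Why: Standard silylation of a secondary alcohol; the triethylsilyl ether should survive the Grignard and enolate steps and come off under mild acid that leaves an alkenyl triflate untouched.

Step 5
Reactants: 7 silylated Weinreb amide
Product: 8 1-[(1S,2R,4R,5S,6R)-5-methyl-6-(triethylsilyloxy)-7-oxabicyclo[2.2.1]heptan-2-yl]ethan-1-one (acetyl endo)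
Conditions: MeMgBr (1.5 equiv), THF, −20 to 0 °C; aq. NH4Cl
Reagents that add atoms: methylmagnesium bromide, C[Mg]Br
Why: Weinreb ketone synthesis: the chelated tetrahedral intermediate stops at the ketone stage and collapses only on quench, so the endo acetyl group is not exposed to base and C5 should not epimerise.

Step 6
Reactants: 8 methyl ketone
Product: 10 1-[(1S,2R,4R,5S,6R)-5-methyl-6-(triethylsilyloxy)-7-oxabicyclo[2.2.1]heptan-2-yl]ethenyl trifluoromethanesulfonate, via potassium enolate 9 (not isolated)
Conditions: KN(SiMe3)2 (1.1 equiv), THF, −78 °C; then PhNTf2, −78 to −20 °C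
Reagents that add atoms: N-phenylbis(trifluoromethanesulfonimide), O=S(=O)(N(c1ccccc1)S(=O)(=O)C(F)(F)F)C(F)(F)F
Why: Kinetic deprotonation of a methyl ketone by a hindered amide base takes the methyl hydrogen in preference to the ring methine, and the enolate is O-triflated; keeping the temperature low should prevent equilibration to the ring-side enolate, which would epimerise C5 or expel the bridge oxygen from C6.

Step 7
Reactants: 10 silylated alkenyl triflate
Product: 11 1-[(1S,2R,4R,5R,6R)-6-hydroxy-5-methyl-7-oxabicyclo[2.2.1]heptan-2-yl]ethenyl trifluoromethanesulfonate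
Conditions: PPTS, MeOH, rt
Reagents that add atoms: none
Why: Acid-catalysed methanolysis of a secondary triethylsilyl ether; the alkenyl triflate and the bridging ether are stable to pyridinium tosylate.

Step 8
Reactants: 11 exo alcohol
Product: 12 1-[(1S,2R,4R,5S)-5-methyl-6-oxo-7-oxabicyclo[2.2.1]heptan-2-yl]ethenyl trifluoromethanesulfonate
Conditions: Dess–Martin periodinane, CH2Cl2, rt
Reagents that add atoms: none
Why: Dess–Martin oxidation of a secondary alcohol under near-neutral conditions, so the β-alkoxy ketone should not open prematurely; C6 is a bridgehead and cannot epimerise.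

Step 9
Reactants: 12 oxa-bridged ketone
Product: 14 1-[(1R,2S)-2-hydroxy-4-methyl-3-oxocyclohex-4-en-1-yl]ethenyl trifluoromethanesulfonate, via trimethylsilyl ether 13 (not isolated)
Conditions: Me3SiOTf (1.5 equiv), Et3N (2 equiv), CH2Cl2, −78 to 0 °C; then 1 M HCl, THF, 0 °C
Reagents that add atoms: none
Why: Known opening of 7-oxabicyclo[2.2.1]heptan-2-ones to 6-oxygenated cyclohex-2-enones: the ketone can form a silyl enol ether only towards C2, and silyl-assisted cleavage of the allylic C3–O bond then releases the ring strain and gives the C2=C3 enone with the bridge oxygen left on C6; C5 and C6 are not touched, C5–H is only allylic, and dilute acid removes the trimethylsilyl group.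

Step 10
Reactants: 15 4-methylpent-3-en-1-ol
Product: 16 4-methylpent-3-enal
Conditions: Dess–Martin periodinane, NaHCO3, CH2Cl2, 0 °C; short silica plug, solution used at once
Reagents that add atoms: none
Why: Buffered Dess–Martin oxidation of a primary alcohol; neutral conditions and immediate use should keep the β,γ-alkene from moving into conjugation.

Step 11
Reactants: 14 hydroxy enone alkenyl triflate; 16 4-methylpent-3-enal
Product: 17 (5S,6S)-6-hydroxy-5-[(3R)-3-hydroxy-6-methylhepta-1,5-dien-2-yl]-2-methylcyclohex-2-en-1-one
Conditions: CrCl2 (4 equiv), NiCl2 (5 mol %), (S)-N-[2-(4-isopropyl-4,5-dihydro-1,3-oxazol-2-yl)-6-methylphenyl]methanesulfonamide (4.4 equiv), Et3N (4.4 equiv), 16 (3 equiv), THF, rt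
Reagents that add atoms: none
Why: Nozaki–Hiyama–Kishi coupling: zerovalent nickel inserts into the C–OTf bond, the alkenyl group passes to trivalent chromium and adds to the aldehyde only, with ketone, enone and free hydroxyl tolerated; C8 is set by the chiral sulfonamide ligand on chromium (reagent control), since the ring stereocentres are too remote to help.

Step 12
Reactants: 17 diol; 18 3-methylbut-2-enoic acid (3 equiv)
Product: 19 (1S,6S)-3-methyl-6-[(3R)-6-methyl-3-(3-methylbut-2-enoyloxy)hepta-1,5-dien-2-yl]-2-oxocyclohex-3-en-1-yl 3-methylbut-2-enoate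
Conditions: N,N'-diisopropylcarbodiimide, DMAP (cat.), CH2Cl2, 0 °C to rt
Reagents that add atoms: none
Why: Steglich esterification of both secondary hydroxyls with retention at C6 and C8; a low DMAP loading limits deconjugation of the senecioyl group, and any epimerisation at C6 would favour the trans (diequatorial) arrangement that is wanted.

Step 13
Reactants: 19 diester enone
Product: 20 (1S,2S,6S)-2-hydroxy-3-methyl-6-[(3R)-6-methyl-3-(3-methylbut-2-enoyloxy)hepta-1,5-dien-2-yl]cyclohex-3-en-1-yl 3-methylbut-2-enoate
Conditions: NaBH4, CeCl3·7H2O, MeOH, −78 °C; acetone then aq. NH4Cl at −78 °C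
Reagents that add atoms: none
Why: Luche reduction is 1,2-selective and leaves the unsaturated esters alone; axial hydride delivery to C1 of the half-chair with diequatorial C5 and C6 substituents should give the pseudo-equatorial hydroxyl, cis to the C5 side chain and trans to the C6 ester, as is usual for 5-substituted 2-methylcyclohex-2-enones.

Step 14
Reactants: 20 allylic alcohol
Product: 21 (1R,2R,3S,4S,6S)-2-hydroxy-1-methyl-4-[(3R)-6-methyl-3-(3-methylbut-2-enoyloxy)hepta-1,5-dien-2-yl]-7-oxabicyclo[4.1.0]heptan-3-yl 3-methylbut-2-enoate (epoxide cis to the hydroxyl)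
Conditions: VO(acac)2 (5 mol %), t-BuOOH (1.5 equiv), CH2Cl2, 0 °C to rt
Reagents that add atoms: tert-butyl hydroperoxide, CC(C)(C)OO
Why: Hydroxyl-directed epoxidation: the vanadate ester of the C1 hydroxyl delivers oxygen to the syn face of C2=C3 and so sets C2 and C3; the other alkenes have no free hydroxyl nearby (prenyl, 1,1-disubstituted) or are electron-poor (senecioates) and should not react.

Step 15
Reactants: 21 epoxy alcohol
Product: 22 (1S,3S,4S,6S)-1-methyl-4-[(3R)-6-methyl-3-(3-methylbut-2-enoyloxy)hepta-1,5-dien-2-yl]-2-oxo-7-oxabicyclo[4.1.0]heptan-3-yl 3-methylbut-2-enoate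
Conditions: Dess–Martin periodinane, NaHCO3, CH2Cl2, 0 °C to rt
Reagents that add atoms: none
Why: Buffered Dess–Martin oxidation turns the C1 carbinol into the ketone without opening the epoxide or epimerising C6, and gives the target.

## Compound list

1 | 3-methylfuran | Cc1ccoc1 | starting material
2 | 3-acryloyl-1,3-oxazolidin-2-one | C=CC(=O)N1CCOC1=O | starting material
3 | 3-[(1R,2R,4R)-5-methyl-7-oxabicyclo[2.2.1]hept-5-ene-2-carbonyl]-1,3-oxazolidin-2-one (endo) | O=C(N1CCOC1=O)[C@@H]1C[C@H]2O[C@@H]1C=C2C | intermediate
4 | (1R,2R,4R)-N-methoxy-N,5-dimethyl-7-oxabicyclo[2.2.1]hept-5-ene-2-carboxamide (endo) | CON(C)C(=O)[C@@H]1C[C@H]2O[C@@H]1C=C2C | intermediate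
5 | 6-exo-boranyl-N-methoxy-N,5-endo-dimethyl-7-oxabicyclo[2.2.1]heptane-2-endo-carboxamide (alkylborane) | CON(C)C(=O)[C@@H]1C[C@H]2O[C@@H]1[C@H](B)[C@H]2C | intermediate
6 | (1S,2R,4R,5R,6R)-6-hydroxy-N-methoxy-N,5-dimethyl-7-oxabicyclo[2.2.1]heptane-2-carboxamide | CON(C)C(=O)[C@@H]1C[C@H]2O[C@@H]1[C@H](O)[C@H]2C | intermediate
7 | (1S,2R,4R,5S,6R)-N-methoxy-N,5-dimethyl-6-(triethylsilyloxy)-7-oxabicyclo[2.2.1]heptane-2-carboxamide | CON(C)C(=O)[C@@H]1C[C@H]2O[C@@H]1[C@H](O[Si](CC)(CC)CC)[C@H]2C | intermediate
8 | 1-[(1S,2R,4R,5S,6R)-5-methyl-6-(triethylsilyloxy)-7-oxabicyclo[2.2.1]heptan-2-yl]ethan-1-one | CC(=O)[C@@H]1C[C@H]2O[C@@H]1[C@H](O[Si](CC)(CC)CC)[C@H]2C | intermediate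
9 | potassium enolate of 8 (terminal, on the methyl side) | C=C([O-])[C@@H]1C[C@H]2O[C@@H]1[C@H](O[Si](CC)(CC)CC)[C@H]2C.[K+] | intermediate
10 | 1-[(1S,2R,4R,5S,6R)-5-methyl-6-(triethylsilyloxy)-7-oxabicyclo[2.2.1]heptan-2-yl]ethenyl trifluoromethanesulfonate | C=C(OS(=O)(=O)C(F)(F)F)[C@@H]1C[C@H]2O[C@@H]1[C@H](O[Si](CC)(CC)CC)[C@H]2C | intermediate
11 | 1-[(1S,2R,4R,5R,6R)-6-hydroxy-5-methyl-7-oxabicyclo[2.2.1]heptan-2-yl]ethenyl trifluoromethanesulfonate | C=C(OS(=O)(=O)C(F)(F)F)[C@@H]1C[C@H]2O[C@@H]1[C@H](O)[C@H]2C | intermediate
12 | 1-[(1S,2R,4R,5S)-5-methyl-6-oxo-7-oxabicyclo[2.2.1]heptan-2-yl]ethenyl trifluoromethanesulfonate | C=C(OS(=O)(=O)C(F)(F)F)[C@@H]1C[C@H]2O[C@@H]1C(=O)[C@H]2C | intermediate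
13 | 1-[(1R,2S)-4-methyl-3-oxo-2-(trimethylsilyloxy)cyclohex-4-en-1-yl]ethenyl trifluoromethanesulfonate | C=C(OS(=O)(=O)C(F)(F)F)[C@@H]1CC=C(C)C(=O)[C@H]1O[Si](C)(C)C | intermediate
14 | 1-[(1R,2S)-2-hydroxy-4-methyl-3-oxocyclohex-4-en-1-yl]ethenyl trifluoromethanesulfonate | C=C(OS(=O)(=O)C(F)(F)F)[C@@H]1CC=C(C)C(=O)[C@H]1O | intermediate
15 | 4-methylpent-3-en-1-ol | CC(C)=CCCO | starting material
16 | 4-methylpent-3-enal | CC(C)=CCC=O | intermediate
17 | (5S,6S)-6-hydroxy-5-[(3R)-3-hydroxy-6-methylhepta-1,5-dien-2-yl]-2-methylcyclohex-2-en-1-one | C=C([C@@H](CC=C(C)C)O)[C@@H]1CC=C(C)C(=O)[C@H]1O | intermediate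
18 | 3-methylbut-2-enoic acid | CC(C)=CC(=O)O | starting material
19 | (1S,6S)-3-methyl-6-[(3R)-6-methyl-3-(3-methylbut-2-enoyloxy)hepta-1,5-dien-2-yl]-2-oxocyclohex-3-en-1-yl 3-methylbut-2-enoate | C=C([C@@H](CC=C(C)C)OC(=O)C=C(C)C)[C@@H]1CC=C(C)C(=O)[C@H]1OC(=O)C=C(C)C | intermediate
20 | (1S,2S,6S)-2-hydroxy-3-methyl-6-[(3R)-6-methyl-3-(3-methylbut-2-enoyloxy)hepta-1,5-dien-2-yl]cyclohex-3-en-1-yl 3-methylbut-2-enoate | C=C([C@@H](CC=C(C)C)OC(=O)C=C(C)C)[C@@H]1CC=C(C)[C@H](O)[C@H]1OC(=O)C=C(C)C | intermediate
21 | (1R,2R,3S,4S,6S)-2-hydroxy-1-methyl-4-[(3R)-6-methyl-3-(3-methylbut-2-enoyloxy)hepta-1,5-dien-2-yl]-7-oxabicyclo[4.1.0]heptan-3-yl 3-methylbut-2-enoate | C=C([C@@H](CC=C(C)C)OC(=O)C=C(C)C)[C@@H]1C[C@@H]2O[C@]2(C)[C@H](O)[C@H]1OC(=O)C=C(C)C | intermediate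
22 | (1S,3S,4S,6S)-1-methyl-4-[(3R)-6-methyl-3-(3-methylbut-2-enoyloxy)hepta-1,5-dien-2-yl]-2-oxo-7-oxabicyclo[4.1.0]heptan-3-yl 3-methylbut-2-enoate | C=C([C@@H](CC=C(C)C)OC(=O)C=C(C)C)[C@@H]1C[C@@H]2O[C@]2(C)C(=O)[C@H]1OC(=O)C=C(C)C | target

## Step count and risk

Total step count: 15. Longest linear sequence: 14 steps (steps 1 to 9 and 11 to 15); step 10 prepares the aldehyde.

**Step 1 (key step).** A single methyl group may polarise the furan too weakly, so regiocontrol could be lost. The adduct may also revert on the Lewis acid and re-form as the exo isomer with loss of enantiopurity, or the furan may undergo conjugate alkylation at its free α-position instead of cycloaddition. Fallback, auxiliary control in place of catalyst control: setting out from **1**, the cycloaddition would be run with the covalently bound chiral dienophile (S)-3-acryloyl-4-benzyl-1,3-oxazolidin-2-one F1 under Et2AlCl chelation at −78 °C, where the benzyl group blocks one face of the s-cis chelate. The benzyl-oxazolidinone adduct F2 would then be one of a set of diastereomers and regioisomers that can be separated by crystallisation or chromatography. The transamidation of step 2 converts F2 into **4**, where the route is rejoined.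

**Step 9.** Enol silylation at the hindered tertiary α-carbon may be slow, and the liberated α-ketol may isomerise through its enediol (epimerisation at C6, ketol transposition, dehydrative aromatisation) during isolation or in step 11. Fallback: from **12**, irreversible enolate formation with LiN(SiMe3)2 at −78 °C and warming would trigger an E1cB opening, and the alkoxide would be capped in the same flask with tert-butyldimethylsilyl triflate as the tert-butyldimethylsilyl ether F3. F3 would be coupled with **16** as in step 11 to give the silyl ether diol precursor F4, and HF·pyridine would then release **17**, where the route is rejoined.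

**Step 11.** Ligand control at C8 may be weakened by coordination of the free C6 hydroxyl and the ketone to chromium, and the aldehyde may suffer double-bond migration into conjugation before it couples. Fallback, C8 set by reagent-controlled ketone reduction when no other carbonyl is present: from **10**, NiCl2/CrCl2 coupling with **16** without chiral ligand would give the bicyclic allylic alcohol F5 as both C8 epimers. Dess–Martin oxidation gives the enone F6. Corey–Bakshi–Shibata reduction with catecholborane and (S)-1-methyl-3,3-diphenyltetrahydro-1H,3H-pyrrolo[1,2-c][1,3,2]oxazaborole gives the (8R)-alcohol F7, and Steglich esterification with **18** gives the monoester F8. Steps 7, 8 and 9 then apply unchanged and lead through the alcohol F9 and the bridged ketone F10 to the hydroxy enone monoester F11, whose C6 hydroxyl is esterified with **18** to give **19**, where the route is rejoined.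

**Step 13.** Hydride delivery may show poor facial selectivity if the C6 ester distorts the half-chair or binds cerium, and the product may undergo a 6-to-1 acyl shift if the quench is not cold and neutral. Fallback: from **19**, the C1-epimeric alcohol F12 would be separated and inverted by a Mitsunobu reaction with chloroacetic acid (PPh3, diisopropyl azodicarboxylate) to the chloroacetate F13. Thiourea removes the chloroacetyl group selectively in the presence of the two senecioates and gives **20**, where the route is rejoined.

## Further compounds

F1 | step 1 | (S)-3-acryloyl-4-benzyl-1,3-oxazolidin-2-one | C=CC(=O)N1[C@@H](Cc2ccccc2)COC1=O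
F2 | step 1 | (4S)-4-benzyl-3-[(1R,2R,4R)-5-methyl-7-oxabicyclo[2.2.1]hept-5-ene-2-carbonyl]-1,3-oxazolidin-2-one (endo) | O=C(N1[C@@H](Cc2ccccc2)COC1=O)[C@@H]1C[C@H]2O[C@@H]1C=C2C
F3 | step 9 | 1-[(1R,2S)-2-(tert-butyldimethylsilyloxy)-4-methyl-3-oxocyclohex-4-en-1-yl]ethenyl trifluoromethanesulfonate | C=C(OS(=O)(=O)C(F)(F)F)[C@@H]1CC=C(C)C(=O)[C@H]1O[Si](C)(C)C(C)(C)C
F4 | step 9 | (5S,6S)-6-(tert-butyldimethylsilyloxy)-5-[(3R)-3-hydroxy-6-methylhepta-1,5-dien-2-yl]-2-methylcyclohex-2-en-1-one | C=C([C@@H](CC=C(C)C)O)[C@@H]1CC=C(C)C(=O)[C@H]1O[Si](C)(C)C(C)(C)C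
F5 | step 11 | 6-methyl-2-[5-endo-methyl-6-exo-(triethylsilyloxy)-7-oxabicyclo[2.2.1]heptan-2-endo-yl]hepta-1,5-dien-3-ol (both C3 epimers; bicycle as in 10) | C=C(C(O)CC=C(C)C)[C@@H]1C[C@H]2O[C@@H]1[C@H](O[Si](CC)(CC)CC)[C@H]2C
F6 | step 11 | 6-methyl-2-[5-endo-methyl-6-exo-(triethylsilyloxy)-7-oxabicyclo[2.2.1]heptan-2-endo-yl]hepta-1,5-dien-3-one (bicycle as in 10) | C=C(C(=O)CC=C(C)C)[C@@H]1C[C@H]2O[C@@H]1[C@H](O[Si](CC)(CC)CC)[C@H]2C
F7 | step 11 | (3R)-6-methyl-2-[5-endo-methyl-6-exo-(triethylsilyloxy)-7-oxabicyclo[2.2.1]heptan-2-endo-yl]hepta-1,5-dien-3-ol (bicycle as in 10) | C=C([C@@H](CC=C(C)C)O)[C@@H]1C[C@H]2O[C@@H]1[C@H](O[Si](CC)(CC)CC)[C@H]2C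
F8 | step 11 | (3R)-6-methyl-2-[5-endo-methyl-6-exo-(triethylsilyloxy)-7-oxabicyclo[2.2.1]heptan-2-endo-yl]hepta-1,5-dien-3-yl 3-methylbut-2-enoate (bicycle as in 10) | C=C([C@@H](CC=C(C)C)OC(=O)C=C(C)C)[C@@H]1C[C@H]2O[C@@H]1[C@H](O[Si](CC)(CC)CC)[C@H]2C
F9 | step 11 | (3R)-2-[6-exo-hydroxy-5-endo-methyl-7-oxabicyclo[2.2.1]heptan-2-endo-yl]-6-methylhepta-1,5-dien-3-yl 3-methylbut-2-enoate (bicycle as in 11) | C=C([C@@H](CC=C(C)C)OC(=O)C=C(C)C)[C@@H]1C[C@H]2O[C@@H]1[C@H](O)[C@H]2C
F10 | step 11 | (3R)-6-methyl-2-[5-endo-methyl-6-oxo-7-oxabicyclo[2.2.1]heptan-2-endo-yl]hepta-1,5-dien-3-yl 3-methylbut-2-enoate (bicycle as in 12) | C=C([C@@H](CC=C(C)C)OC(=O)C=C(C)C)[C@@H]1C[C@H]2O[C@@H]1C(=O)[C@H]2C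
F11 | step 11 | (3R)-2-[(1S,2S)-2-hydroxy-4-methyl-3-oxocyclohex-4-en-1-yl]-6-methylhepta-1,5-dien-3-yl 3-methylbut-2-enoate | C=C([C@@H](CC=C(C)C)OC(=O)C=C(C)C)[C@@H]1CC=C(C)C(=O)[C@H]1O
F12 | step 13 | (1S,2R,6S)-2-hydroxy-3-methyl-6-[(3R)-6-methyl-3-(3-methylbut-2-enoyloxy)hepta-1,5-dien-2-yl]cyclohex-3-en-1-yl 3-methylbut-2-enoate (C1 epimer of 20 in target numbering) | C=C([C@@H](CC=C(C)C)OC(=O)C=C(C)C)[C@@H]1CC=C(C)[C@@H](O)[C@H]1OC(=O)C=C(C)C
F13 | step 13 | chloroacetate of 20 at the C1 hydroxyl (target numbering) | C=C([C@@H](CC=C(C)C)OC(=O)C=C(C)C)[C@@H]1CC=C(C)[C@H](OC(=O)CCl)[C@H]1OC(=O)C=C(C)C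
A1 | alternative 1 | cyclohexenol bearing both esters and the full side chain (identical with 20) | C=C([C@@H](CC=C(C)C)OC(=O)C=C(C)C)[C@@H]1CC=C(C)[C@H](O)[C@H]1OC(=O)C=C(C)C
A2 | alternative 1 | open-chain α-acyloxy aldehyde with a (Z)-2-iodobut-2-enyl group on C5 | C=C([C@@H](CC=C(C)C)OC(=O)C=C(C)C)[C@H](C/C=C(/C)I)[C@H](OC(=O)C=C(C)C)C=O
A3 | alternative 2 | 2,3-dioxabicyclo[2.2.2]oct-5-ene endoperoxide, peroxide anti to the side chain | C=C([C@@H](CC=C(C)C)O[Si](C)(C)C(C)(C)C)[C@@H]1C[C@H]2OO[C@@H]1C=C2C
A4 | alternative 2 | 5-substituted 2-methylcyclohexa-1,3-diene with the silylated side chain | C=C([C@@H](CC=C(C)C)O[Si](C)(C)C(C)(C)C)[C@@H]1CC=C(C)C=C1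
A5 | alternative 3 | endo adduct, 6-acetyl-5-(trimethylsilylethynyl)-2-methyl-1-(tert-butyldimethylsilyloxy)cyclohex-2-ene (target numbering) | C[Si](C)(C)C#C[C@@H]1CC=C(C)[C@@H](O[Si](C)(C)C(C)(C)C)[C@H]1C(C)=O
A6 | alternative 3 | (E)-1-(tert-butyldimethylsilyloxy)-2-methylbuta-1,3-diene | C=C/C(C)=C/O[Si](C)(C)C(C)(C)C
A7 | alternative 3 | (E)-6-(trimethylsilyl)hex-3-en-5-yn-2-one | CC(=O)/C=C/C#C[Si](C)(C)C
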